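**Strategy.** Ring C is opened at C4–C4a and O1–C2. Read at a higher oxidation level, C2 is a ketone carbon and C4 the β-carbon of an enone, so C2–C3–C4 with ring B and the 3-O-gallate becomes an α-galloyloxy aryl vinyl ketone. Ring A, a symmetric phloroglucinol 5-monogallate, acts as a C,O-bisnucleophile through C4a and O1. One acid-mediated operation (Friedel–Crafts conjugate addition, hemiketalisation, dehydration) should close ring C as an achiral 3-galloyloxy-4H-chromene that already carries all five rings and both esters. An asymmetric syn-hydrogenation of C2=C3 then sets both stereocentres cis, and hydrogenolysis frees the phenols.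

Key step: step 6

Remark: the target is the (2R,3R), 2,3-cis isomer; which antipode of the hydrogenation ligand gives it would be fixed in a first screen (cod = 1,5-cyclooctadiene; iPr-PHOX = 2-[2-(diphenylphosphino)phenyl]-4-isopropyl-4,5-dihydrooxazole; BArF = tetrakis[3,5-bis(trifluoromethyl)phenyl]borate).

Step 1
Reactants: 1 3,4,5-tris(benzyloxy)benzoic acid
Product: 2 3,4,5-tris(benzyloxy)benzoyl chloride
Conditions: (COCl)2, cat. DMF, CH2Cl2, 0 °C to rt
Reagents that add atoms: oxalyl chloride, O=C(Cl)C(=O)Cl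
Why: Acid chloride formation through DMF-derived chloroiminium (Vilsmeier-type) activation is mild enough to leave the benzyl ethers untouched.

Step 2
Reactants: 3 phloroglucinol (4 equiv), 2 3,4,5-tris(benzyloxy)benzoyl chloride
Product: 4 3,5-dihydroxyphenyl 3,4,5-tris(benzyloxy)benzoate
Conditions: pyridine, THF, 0 °C, slow addition of 2
Reagents that add atoms: none
Why: Base-mediated O-acylation of a phenol by an acyl chloride (Schotten–Baumann-type esterification), in which the excess of the threefold-symmetric triol and slow addition should bias the statistics toward the monoester, the unreacted triol being washed out with water.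

Step 3
Reactants: 5 1-(3,4-dihydroxyphenyl)propan-1-one
Product: 6 1-[3,4-bis(benzyloxy)phenyl]propan-1-one
Conditions: BnBr, K2CO3, DMF, 60 °C
Reagents that add atoms: benzyl bromide, BrCc1ccccc1
Why: Williamson ether synthesis on both catechol hydroxyls, which masks ring B with groups that fall in the last step.

Step 4
Reactants: 6 1-[3,4-bis(benzyloxy)phenyl]propan-1-one
Product: 7 1-[3,4-bis(benzyloxy)phenyl]propane-1,2-dione
Conditions: SeO2, 1,4-dioxane/H2O, reflux
Reagents that add atoms: selenium dioxide, O=[Se]=O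
Why: Riley oxidation of the only activated methylene, the CH2 next to the aryl ketone, should give the 1,2-diketone.

Step 5
Reactants: 7 1-[3,4-bis(benzyloxy)phenyl]propane-1,2-dione, 2 3,4,5-tris(benzyloxy)benzoyl chloride
Product: 8 3-[3,4-bis(benzyloxy)phenyl]-3-oxoprop-1-en-2-yl 3,4,5-tris(benzyloxy)benzoate
Conditions: Et3N, DMPU, THF, −20 °C to rt
Reagents that add atoms: none
Why: O-Acylation of an α-diketone enolate, in which enolisation is possible only toward the methyl group and the amine-derived enolate/acyl chloride pair should favour the enol ester, a captodative 1-aroylvinyl carboxylate.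

Step 6
Reactants: 4 3,5-dihydroxyphenyl 3,4,5-tris(benzyloxy)benzoate (2 equiv), 8 3-[3,4-bis(benzyloxy)phenyl]-3-oxoprop-1-en-2-yl 3,4,5-tris(benzyloxy)benzoate
Product: 11 2-[3,4-bis(benzyloxy)phenyl]-7-hydroxy-4H-chromene-3,5-diyl bis[3,4,5-tris(benzyloxy)benzoate], via open-chain aryl ketone 9 (not isolated), via 2-hydroxychroman hemiketal 10 (not isolated)
Conditions: Sc(OTf)3 (10 mol%), MeCN/CH2Cl2, 0 °C to rt; then CSA (10 mol%), 4 Å MS, 40 °C
Reagents that add atoms: none
Why: The Lewis acid activates the enone carbonyl of 8, and C4/C6 of resorcinol 4 (equivalent by symmetry, each ortho to one hydroxyl and para to the other) attacks the unsubstituted β-carbon in a Friedel–Crafts conjugate addition, forming C4–C4a and, after tautomerisation, aryl ketone 9. The adjacent hydroxyl then adds to the ketone (6-exo-trig hemiketalisation, O1–C2) to give 10, and acid-promoted loss of water through the aryl-stabilised oxocarbenium ion with deprotonation at C3 should deliver the conjugated enol ester 11. The closest known reaction type is the acid-catalysed annulation of electron-rich phenols with vinyl ketones to 2-hydroxychromans and 4H-chromenes, together with Friedel–Crafts additions of arenes to 1-acylvinyl carboxylates. No stereocentre remains in 11 (the C3 centre of 9 is erased on dehydration), so no stereocontrol is needed here. The selectivity required is regiochemical, attack at the carbon flanked by hydroxyl and gallate and not at the carbon between the two hydroxyls, which the stronger para-hydroxyl activation and the two-to-one statistical weight should secure, while only the hydroxyl next to the new C–C bond can reach the ketone. The excess of 4 should suppress a second annulation on the remaining free phenol of 11.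

Step 7
Reactants: 11 2-[3,4-bis(benzyloxy)phenyl]-7-hydroxy-4H-chromene-3,5-diyl bis[3,4,5-tris(benzyloxy)benzoate]
Product: 12 (2R,3R)-2-[3,4-bis(benzyloxy)phenyl]-7-hydroxy-3,4-dihydro-2H-chromene-3,5-diyl bis[3,4,5-tris(benzyloxy)benzoate]
Conditions: H2 (50 bar), [Ir(cod)(iPr-PHOX)]BArF (2 mol%), CH2Cl2, rt
Reagents that add atoms: none
Why: Iridium-catalysed asymmetric hydrogenation of a cyclic enol ether double bond (a reaction type known for 2-aryl-4H-chromenes and for tetrasubstituted alkenes), in which syn delivery of H2 to C2=C3 makes H-2 and H-3 cis, hence ring B and the 3-O-gallate cis, and the chiral N,P ligand selects the face that gives 2R,3R.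

Step 8
Reactants: 12 (2R,3R)-2-[3,4-bis(benzyloxy)phenyl]-7-hydroxy-3,4-dihydro-2H-chromene-3,5-diyl bis[3,4,5-tris(benzyloxy)benzoate]
Product: 13 epicatechin 3,5-di-O-gallate, (2R,3R)-2-(3,4-dihydroxyphenyl)-7-hydroxy-3,4-dihydro-2H-chromene-3,5-diyl bis(3,4,5-trihydroxybenzoate)
Conditions: H2 (1 atm), Pd(OH)2/C, THF/MeOH, rt
Reagents that add atoms: none
Why: Neutral hydrogenolysis of the eight benzyl ethers should leave both gallate esters, the C2–O1 ether of the flavan and the two stereocentres untouched.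

**Compound list**

1 | 3,4,5-tris(benzyloxy)benzoic acid | O=C(O)c1cc(OCc2ccccc2)c(OCc2ccccc2)c(OCc2ccccc2)c1 | starting material
2 | 3,4,5-tris(benzyloxy)benzoyl chloride | O=C(Cl)c1cc(OCc2ccccc2)c(OCc2ccccc2)c(OCc2ccccc2)c1 | intermediate
3 | phloroglucinol (benzene-1,3,5-triol) | Oc1cc(O)cc(O)c1 | starting material
4 | 3,5-dihydroxyphenyl 3,4,5-tris(benzyloxy)benzoate | O=C(Oc1cc(O)cc(O)c1)c1cc(OCc2ccccc2)c(OCc2ccccc2)c(OCc2ccccc2)c1 | intermediate
5 | 1-(3,4-dihydroxyphenyl)propan-1-one | CCC(=O)c1ccc(O)c(O)c1 | starting material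
6 | 1-[3,4-bis(benzyloxy)phenyl]propan-1-one | CCC(=O)c1ccc(OCc2ccccc2)c(OCc2ccccc2)c1 | intermediate
7 | 1-[3,4-bis(benzyloxy)phenyl]propane-1,2-dione | CC(=O)C(=O)c1ccc(OCc2ccccc2)c(OCc2ccccc2)c1 | intermediate
8 | 3-[3,4-bis(benzyloxy)phenyl]-3-oxoprop-1-en-2-yl 3,4,5-tris(benzyloxy)benzoate | C=C(OC(=O)c1cc(OCc2ccccc2)c(OCc2ccccc2)c(OCc2ccccc2)c1)C(=O)c1ccc(OCc2ccccc2)c(OCc2ccccc2)c1 | intermediate
9 | open-chain ketone, 1-[3,4-bis(benzyloxy)phenyl]-3-{2,4-dihydroxy-6-[3,4,5-tris(benzyloxy)benzoyloxy]phenyl}-1-oxopropan-2-yl 3,4,5-tris(benzyloxy)benzoate (racemic, not isolated) | O=C(Oc1cc(O)cc(O)c1CC(OC(=O)c1cc(OCc2ccccc2)c(OCc2ccccc2)c(OCc2ccccc2)c1)C(=O)c1ccc(OCc2ccccc2)c(OCc2ccccc2)c1)c1cc(OCc2ccccc2)c(OCc2ccccc2)c(OCc2ccccc2)c1 | intermediate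
10 | hemiketal, 2-[3,4-bis(benzyloxy)phenyl]-2,7-dihydroxy-3,4-dihydro-2H-chromene-3,5-diyl bis[3,4,5-tris(benzyloxy)benzoate] (mixture of stereoisomers, not isolated) | O=C(Oc1cc(O)cc2OC(O)(c3ccc(OCc4ccccc4)c(OCc4ccccc4)c3)C(OC(=O)c3cc(OCc4ccccc4)c(OCc4ccccc4)c(OCc4ccccc4)c3)Cc12)c1cc(OCc2ccccc2)c(OCc2ccccc2)c(OCc2ccccc2)c1 | intermediate
11 | 2-[3,4-bis(benzyloxy)phenyl]-7-hydroxy-4H-chromene-3,5-diyl bis[3,4,5-tris(benzyloxy)benzoate] (achiral) | O=C(Oc1cc(O)cc2OC(c3ccc(OCc4ccccc4)c(OCc4ccccc4)c3)=C(OC(=O)c3cc(OCc4ccccc4)c(OCc4ccccc4)c(OCc4ccccc4)c3)Cc12)c1cc(OCc2ccccc2)c(OCc2ccccc2)c(OCc2ccccc2)c1 | intermediate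
12 | (2R,3R)-2-[3,4-bis(benzyloxy)phenyl]-7-hydroxy-3,4-dihydro-2H-chromene-3,5-diyl bis[3,4,5-tris(benzyloxy)benzoate] | O=C(Oc1cc(O)cc2c1C[C@@H](OC(=O)c1cc(OCc3ccccc3)c(OCc3ccccc3)c(OCc3ccccc3)c1)[C@@H](c1ccc(OCc3ccccc3)c(OCc3ccccc3)c1)O2)c1cc(OCc2ccccc2)c(OCc2ccccc2)c(OCc2ccccc2)c1 | intermediate
13 | epicatechin 3,5-di-O-gallate, (2R,3R) | O=C(Oc1cc(O)cc2c1C[C@@H](OC(=O)c1cc(O)c(O)c(O)c1)[C@@H](c1ccc(O)c(O)c1)O2)c1cc(O)c(O)c(O)c1 | target

**Count and risks**

Total steps: 8. Longest linear sequence: 6 (steps 3, 4, 5, 6, 7, 8).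

Step 7 is the most likely to fail. The tetrasubstituted, electron-rich enol-ester double bond may be reduced sluggishly, with poor enantiofacial selectivity, or only after acid-induced double-bond migration by the iridium hydride. Fallback: setting out from 11, an ionic hydrogenation (Et3SiH, CF3CO2H, CH2Cl2, −20 °C) should protonate C3 and deliver hydride to the C2 oxocarbenium ion anti to the participating 3-O-galloyl carbonyl. This should give the 2,3-cis flavan as a racemate, that is 12 together with its mirror image (2S,3S)-2-[3,4-bis(benzyloxy)phenyl]-7-hydroxy-3,4-dihydro-2H-chromene-3,5-diyl bis[3,4,5-tris(benzyloxy)benzoate] F1. Preparative chromatography on a chiral stationary phase then comes back to the route at 12.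

Step 6 is second. Friedel–Crafts attack may occur at the carbon between the two hydroxyls, the phenol oxygen may add in place of carbon (oxa-Michael addition), the product may be annulated a second time, or the enone may oligomerise under acid. Fallback: setting out from 4, statistical monosilylation (TIPSCl, imidazole, DMF, 0 °C) should give 3-hydroxy-5-[(triisopropylsilyl)oxy]phenyl 3,4,5-tris(benzyloxy)benzoate F2. Its bulky silyl ether shields both carbons next to it, so only the carbon between hydroxyl and gallate stays open and only one hydroxyl is free. The same acid-mediated annulation with 8 should then give 2-[3,4-bis(benzyloxy)phenyl]-7-[(triisopropylsilyl)oxy]-4H-chromene-3,5-diyl bis[3,4,5-tris(benzyloxy)benzoate] F3. Buffered desilylation (TBAF, AcOH, THF, 0 °C) comes back to the route at 11.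

Step 5 is third. C-Acylation or aldol self-condensation of the diketone enolate may compete, and the captodative vinyl ester may polymerise on concentration. Fallback: setting out from 6 and acid 1, an iodide-catalysed oxidative α-acyloxylation (Bu4NI cat., tBuOOH, EtOAc, 75 °C) should give racemic 1-[3,4-bis(benzyloxy)phenyl]-1-oxopropan-2-yl 3,4,5-tris(benzyloxy)benzoate F4. α-Selenenylation through the enol (PhSeCl, EtOAc, rt) should give 1-[3,4-bis(benzyloxy)phenyl]-1-oxo-2-(phenylselanyl)propan-2-yl 3,4,5-tris(benzyloxy)benzoate F5. Oxidation (H2O2, pyridine, CH2Cl2, 0 °C to rt) with selenoxide syn-elimination, for which only the methyl hydrogens are available, comes back to the route at 8 and bypasses 7.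

**Further compounds**

F1 | step 7 | (2S,3S)-2-[3,4-bis(benzyloxy)phenyl]-7-hydroxy-3,4-dihydro-2H-chromene-3,5-diyl bis[3,4,5-tris(benzyloxy)benzoate] (enantiomer of 12) | O=C(Oc1cc(O)cc2c1C[C@H](OC(=O)c1cc(OCc3ccccc3)c(OCc3ccccc3)c(OCc3ccccc3)c1)[C@H](c1ccc(OCc3ccccc3)c(OCc3ccccc3)c1)O2)c1cc(OCc2ccccc2)c(OCc2ccccc2)c(OCc2ccccc2)c1
F2 | step 6 | 3-hydroxy-5-[(triisopropylsilyl)oxy]phenyl 3,4,5-tris(benzyloxy)benzoate | O=C(Oc1cc(O)cc(O[Si](C(C)C)(C(C)C)C(C)C)c1)c1cc(OCc2ccccc2)c(OCc2ccccc2)c(OCc2ccccc2)c1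
F3 | step 6 | 2-[3,4-bis(benzyloxy)phenyl]-7-[(triisopropylsilyl)oxy]-4H-chromene-3,5-diyl bis[3,4,5-tris(benzyloxy)benzoate] | O=C(Oc1cc(O[Si](C(C)C)(C(C)C)C(C)C)cc2OC(c3ccc(OCc4ccccc4)c(OCc4ccccc4)c3)=C(OC(=O)c3cc(OCc4ccccc4)c(OCc4ccccc4)c(OCc4ccccc4)c3)Cc12)c1cc(OCc2ccccc2)c(OCc2ccccc2)c(OCc2ccccc2)c1
F4 | step 5 | 1-[3,4-bis(benzyloxy)phenyl]-1-oxopropan-2-yl 3,4,5-tris(benzyloxy)benzoate (racemic) | CC(OC(=O)c1cc(OCc2ccccc2)c(OCc2ccccc2)c(OCc2ccccc2)c1)C(=O)c1ccc(OCc2ccccc2)c(OCc2ccccc2)c1
F5 | step 5 | 1-[3,4-bis(benzyloxy)phenyl]-1-oxo-2-(phenylselanyl)propan-2-yl 3,4,5-tris(benzyloxy)benzoate (racemic) | CC([Se]c1ccccc1)(OC(=O)c1cc(OCc2ccccc2)c(OCc2ccccc2)c(OCc2ccccc2)c1)C(=O)c1ccc(OCc2ccccc2)c(OCc2ccccc2)c1
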